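How much E will Thursday's flask hold at 44 min, with less X than any earlier flask and a third of their Z? We answer it alongside the two questions on Monday's and Sunday's flasks.

| flask | X | Z | E | time |
|---|---|---|---|---|
| Monday's | 120 mM | 2.40 mM |  |  |
| Sunday's | 48.0 mM | 2.40 mM |  |  |
| Wednesday's | 120 mM | 2.40 mM | 60.0 mM |  |
| Thursday's | 40.0 mM | 0.790 mM |  | 44 min |

- Monday's run (time / min: [E] / mM): 5.5: 12.0; 11: 21.2; 16: 30.1; 22: 40.2; 28: 49.3; 33: 57.9; 38: 62.7; 44: 72.1
- Sunday's run (time / min: [E] / mM): 5.5: 7.4; 11: 12.7; 16: 18.5; 22: 22.6; 28: 28.2; 33: 33.9; 38: 35.9; 44: 36.5
- Wednesday's run (time / min: [E] / mM): 5.5: 70.2; 11: 79.8; 16: 89.5; 22: 100.8; 28: 110.8; 33: 118.9; 38: 124.7; 44: 131.8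

(scatter of a reading: 1 mM)

- order of the initial rate in [X], near the charge of the Monday's run, the rate being that where two percent of its X are E (one fixed amount of E, the same in the runs compared)
- the Sunday's run starts with 72.0 mM less of X than the Monday's run, and with no E. Compared where both hold the same amount of X, once fifteen percent of what the Sunday's run was charged with has turned into E, is the Sunday's run faster, slower or alike (within a tenth)?
- E in the Thursday's run at 44 min, as a share of the X charged

- Overall: X -> E, with Z as catalyst.
- Constant volume, constant temperature.
- The analysis sees a species whether free or bound.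
- An order is taken over about fifteen percent of the charge, up and down.

We turn the settings one at a time, asking first what each should do by hand.

1. Added E. If E held on to Z, Wednesday's flask should lag. Yet it made 71.8 mM of new E by 44 min, and Monday's flask made 72.1 mM, a gap within the scatter. So we leave E out of the rate.

2. Charge of X. By hand, first order in X means a rate ratio of 2.50 between Monday's charge and Sunday's. Over the first 16 min, Monday's flask averaged 1.88 mM min⁻¹ and Sunday's 1.16 mM min⁻¹, a ratio of just 1.63. So the rate levels off, and we write rate = V·cX/(K + cX), which integrates to V·t = K·ln(charge/cX) + cE made.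

Setting the last readings of Monday's and Sunday's flasks against each other gives K = 69.7 mM, the half-speed level, the cX at which the rate is half its top value V. V reads 3.09 mM min⁻¹. The order at a given cX is K/(K + cX), so 0.368 at Monday's charge. With the same Z and E without effect, Sunday's and Monday's flasks should run alike at equal cX, though Monday's readings stop short of the point asked about.

3. Z. No earlier flask changed it, so we assume proportion: Thursday's V becomes 1.02 mM min⁻¹. Holding the starting rate over 44 min makes 16.3 mM. Taking the rate at the halfway cX of 31.8 mM instead gives 14.0 mM, a share of 35.1%.

The forecast, close to our figures, says 0.4, alike and 36%, assuming the “rate is first order in Z”.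

The simulation gives 0.41, alike and, for Thursday's flask, 44.9%, which is 9.8 percentage points above our share.

    2 Z ⇌ Z2, settled at all times (352.0 M⁻¹)
    Z + X → E + Z (49.80 M⁻¹ min⁻¹)
    2 X ⇌ X2, settled at all times (16.30 M⁻¹)
    Z + X ⇌ ZX, settled at all times (26.20 M⁻¹)

Keeping K, Thursday's E asks for a top speed of 1.35 mM min⁻¹. That is 0.437 of Monday's V on 0.329 of its Z, so V fell less than Z did. On Wednesday's flask, K = 69.7 mM and V give 16.2 min for the E made to reach a quarter of the X charged, and the flask's time is 16.0 min. The association of Z + X to ZX lowers the order in X: Monday's flask has order 0.41 with it and 0.64 without it.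

(The numbers in the tables were computed on assumed constants, noise included.)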